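**Plan**

- Retrosynthesis: the three silyl ethers are cut last. The oxolane C3 CH2OH is taken back to a carboxylic acid and the ring A benzyl CH2 to a benzylic lactone C–O bond, which gives the cis-fused furofuranone 28.
- In 28 the oxolane C2–C3 bond is cut (rhodium carbenoid C–H insertion) to the α-diazo lactone 27. The ether arm of 27 is cut at its benzylic C–O bond into lactone diol 7 and the dihydrobenzofuranylmethyl imidate 22.
- Forward order of ring formation: butyrolactone (step 4), cis-dihydrobenzofuran (step 11), union by etherification (step 16), oxolane (step 19), lactone opened again (step 20).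
- Stereochemistry: oxolane C4 comes from the Sharpless epoxidation of step 4. Dihydrobenzofuran C2 and C3 come from the chiral dirhodium carboxylate of step 11. Oxolane C2 and C3 come from the cis-fused, endo-selective insertion of step 19, relayed from C4.
- Enabling feature: the oxolane ring (O1, C2–C5) carries the aryl group at C2, CH2OH at C3 and the benzyl group at C4 on one face and the C4 hydroxyl on the other. It is therefore a 3,7-dioxabicyclo[3.3.0]octan-2-one (C3 CH2OH = lactone carbonyl, C4 benzyl CH2 = lactone O–CH–aryl carbon) with the lactone reduced open, and C2–H is an ether C–H five atoms from the lactone α-carbon.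

Key step: step 19

Abbreviations: Ar1 = 4-(benzyloxy)-3-methoxyphenyl. Ar2 = 3-methoxy-4-[tri(propan-2-yl)silyloxy]phenyl. DBF = (2R,3R)-3-{[tert-butyl(dimethyl)silyl]oxymethyl}-7-methoxy-2-Ar2-2,3-dihydro-1-benzofuran-5-yl (2,3-cis). Oxolane locants: O1, C2 (aryl), C3, C4 (carbinol), C5.

Assumption: Rh2(S-PTTL)4, dirhodium tetrakis[N-phthaloyl-(S)-tert-leucinate], is taken to give the 2R series in step 11, as for related aryl benzyl ethers. If the sense is opposite, the (R)-configured catalyst is used and nothing else changes.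

**Route**

Step 1
Reactants: 1 4-(benzyloxy)-3-methoxybenzaldehyde; 2 dimethyl succinate
Product: 3 (3E)-4-Ar1-3-(methoxycarbonyl)but-3-enoic acid
Conditions: NaOMe, MeOH, reflux; then aq. HCl
Reagents that add atoms: none
Why: Stobbe condensation: the succinate enolate adds to the aldehyde, the aldolate lactonises and the paraconate opens by E1cB elimination to the half-ester, in which the aryl group lies trans to the conjugated ester (E) and the two carboxyl groups are already differentiated.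

Step 2
Reactants: 3 (3E)-4-Ar1-3-(methoxycarbonyl)but-3-enoic acid
Product: 4 4-tert-butyl 1-methyl (2E)-2-(Ar1-methylidene)butanedioate
Conditions: Cl3CC(=NH)OtBu (2 equiv), CH2Cl2–cyclohexane, rt
Reagents that add atoms: tert-butyl 2,2,2-trichloroacetimidate, CC(C)(C)OC(=N)C(Cl)(Cl)Cl
Why: O-alkylation of a carboxylic acid by a trichloroacetimidate (the acid protonates the imidate and captures the tert-butyl cation); the tert-butyl ester resists the hydride of step 3 and is the internal nucleophile of step 4.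

Step 3
Reactants: 4 4-tert-butyl 1-methyl (2E)-2-(Ar1-methylidene)butanedioate
Product: 5 tert-butyl (3E)-4-Ar1-3-(hydroxymethyl)but-3-enoate
Conditions: iBu2AlH (2.3 equiv), CH2Cl2, −78 °C; aq. potassium sodium tartrate work-up
Reagents that add atoms: none
Why: Chemoselective iBu2AlH 1,2-reduction of the unhindered conjugated methyl ester to the allylic alcohol at −78 °C, where the tert-butyl ester is not attacked; the alkene geometry is untouched.

Step 4
Reactants: 5 tert-butyl (3E)-4-Ar1-3-(hydroxymethyl)but-3-enoate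
Product: 7 (4S,5R)-5-Ar1-4-hydroxy-4-(hydroxymethyl)oxolan-2-one, via epoxy alcohol 6 (not isolated)
Conditions: Ti(OiPr)4 (10 mol%), L-(+)-diisopropyl tartrate (12 mol%), tBuOOH (2 equiv), 4 Å MS, CH2Cl2, −20 °C; then camphorsulfonic acid (0.3 equiv), −20 → 0 °C
Reagents that add atoms: tert-butyl hydroperoxide, CC(C)(C)OO
Why: Sharpless asymmetric epoxidation of an (E)-2,3-disubstituted allylic alcohol (L-(+)-tartrate should give the (2S,3S)-epoxide, which fixes the quaternary carbinol carbon) followed by acid-induced epoxy ester lactonisation, in which the tert-butyl ester carbonyl oxygen opens the epoxide at its benzylic carbon with inversion and loses isobutene, so that the lactone aryl group ends cis to the tertiary hydroxyl.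

Step 5
Reactants: 8 vanillin
Product: 9 3-methoxy-4-[tri(propan-2-yl)silyloxy]benzaldehyde
Conditions: iPr3SiCl, imidazole, DMF, rt
Reagents that add atoms: chlorotri(propan-2-yl)silane, CC(C)[Si](Cl)(C(C)C)C(C)C
Why: Imidazole-mediated silylation of the phenol; the hindered aryl silyl ether should withstand the alkoxide, amidine, hydride and organolithium steps that follow and is not removed by hydrogenolysis.

Step 6
Reactants: 9 3-methoxy-4-[tri(propan-2-yl)silyloxy]benzaldehyde
Product: 10 Ar2-methanol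
Conditions: NaBH4, MeOH, 0 °C
Reagents that add atoms: none
Why: Borohydride reduction of the aldehyde to the benzylic alcohol; the aryl silyl ether is inert.

Step 7
Reactants: 10 Ar2-methanol; 11 5-bromo-2-hydroxy-3-methoxybenzaldehyde
Product: 12 5-bromo-3-methoxy-2-(Ar2-methoxy)benzaldehyde
Conditions: PPh3, diisopropyl azodicarboxylate, THF, 0 °C → rt
Reagents that add atoms: none
Why: Mitsunobu etherification: the acidic, hydrogen-bonded salicylaldehyde-type phenol is alkylated by the phosphonium-activated benzylic alcohol under neutral conditions that leave the aryl silyl ether in place.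

Step 8
Reactants: 12 5-bromo-3-methoxy-2-(Ar2-methoxy)benzaldehyde
Product: 13 5-bromo-1-methoxy-3-(2-methoxyethenyl)-2-(Ar2-methoxy)benzene (E/Z mixture)
Conditions: Ph3P(CH2OMe)Cl, KOtBu, THF, 0 °C → rt
Reagents that add atoms: (methoxymethyl)triphenylphosphonium chloride, COC[P+](c1ccccc1)(c1ccccc1)c1ccccc1.[Cl-]
Why: Wittig methoxymethylenation of the aldehyde, which adds the one carbon of the future ester; the E/Z ratio of the enol ether is of no consequence.

Step 9
Reactants: 13 5-bromo-1-methoxy-3-(2-methoxyethenyl)-2-(Ar2-methoxy)benzene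
Product: 14 methyl 2-[5-bromo-3-methoxy-2-(Ar2-methoxy)phenyl]acetate
Conditions: pyridinium chlorochromate (C5H5NH[CrO3Cl]), NaOAc, 4 Å MS, CH2Cl2, rt
Reagents that add atoms: pyridinium chlorochromate, [O-][Cr](=O)(=O)Cl.c1cc[nH+]cc1
Why: Chlorochromate oxidation of an enol ether to the ester (electrophilic attack of chromium on the electron-rich enol ether carbon, then collapse of the acetal-type chromate ester), which gives the arylacetate without the aqueous acid that would cleave the p-silyloxybenzyl aryl ether.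

Step 10
Reactants: 14 methyl 2-[5-bromo-3-methoxy-2-(Ar2-methoxy)phenyl]acetate
Product: 15 methyl 2-[5-bromo-3-methoxy-2-(Ar2-methoxy)phenyl]-2-diazoacetate
Conditions: 4-acetamidobenzenesulfonyl azide, DBU, MeCN, 0 °C → rt
Reagents that add atoms: 4-acetamidobenzenesulfonyl azide, CC(=O)Nc1ccc(cc1)S(=O)(=O)N=[N+]=[N-]
Why: Regitz diazo transfer to the benzylic, ester-activated methylene group, the standard entry to aryl diazoacetates.

Step 11
Reactants: 15 methyl 2-[5-bromo-3-methoxy-2-(Ar2-methoxy)phenyl]-2-diazoacetate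
Product: 16 methyl (2R,3S)-5-bromo-7-methoxy-2-Ar2-2,3-dihydro-1-benzofuran-3-carboxylate (2,3-cis)
Conditions: Rh2(S-PTTL)4 (1 mol%), toluene, −78 °C
Reagents that add atoms: none
Why: Enantioselective intramolecular 1,5 C–H insertion of the donor/acceptor rhodium carbenoid into the ArO–CH2–aryl bond, which closes the dihydrofuran ring with the aryl group cis to the ester (the kinetic preference of this insertion) and sets C2 (R) and C3 (S) under control of the chiral carboxylate ligands.

Step 12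
Reactants: 16 methyl (2R,3S)-5-bromo-7-methoxy-2-Ar2-2,3-dihydro-1-benzofuran-3-carboxylate
Product: 17 [(2R,3R)-5-bromo-7-methoxy-2-Ar2-2,3-dihydro-1-benzofuran-3-yl]methanol (2,3-cis)
Conditions: iBu2AlH, CH2Cl2, −78 → −40 °C; aq. potassium sodium tartrate work-up
Reagents that add atoms: none
Why: Ester reduction by a non-basic aluminium hydride at low temperature, so that the epimerisable cis C3 centre is kept (the descriptor becomes 3R only because the priorities change).

Step 13
Reactants: 17 [(2R,3R)-5-bromo-7-methoxy-2-Ar2-2,3-dihydro-1-benzofuran-3-yl]methanol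
Product: 18 (2R,3R)-5-bromo-3-{[tert-butyl(dimethyl)silyl]oxymethyl}-7-methoxy-2-Ar2-2,3-dihydro-1-benzofuran
Conditions: tBuMe2SiCl, imidazole, DMF, rt
Reagents that add atoms: tert-butylchlorodimethylsilane, CC(C)(C)[Si](C)(C)Cl
Why: Standard silylation of the primary alcohol, which must be masked before the organolithium and imidate steps.

Step 14
Reactants: 18 (2R,3R)-5-bromo-3-{[tert-butyl(dimethyl)silyl]oxymethyl}-7-methoxy-2-Ar2-2,3-dihydro-1-benzofuran
Product: 21 DBF-methanol, via aryllithium 19 (not isolated), via aldehyde 20 (not isolated)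
Conditions: nBuLi, THF, −78 °C; DMF, −78 → 0 °C; then MeOH, NaBH4, 0 °C
Reagents that add atoms: N,N-dimethylformamide, CN(C)C=O; n-butyllithium, [Li]CCCC (its lithium stays in 19 only)
Why: Bromine–lithium exchange, formylation of the aryllithium with DMF and borohydride reduction of the liberated aldehyde in one flask; no stereocentre is touched.

Step 15
Reactants: 21 DBF-methanol
Product: 22 DBF-methyl 2,2,2-trichloroacetimidate
Conditions: Cl3CCN, DBU (0.1 equiv), CH2Cl2, 0 °C
Reagents that add atoms: trichloroacetonitrile, ClC(Cl)(Cl)C#N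
Why: Base-catalysed addition of the benzylic alcohol to trichloroacetonitrile gives the imidate, a p-alkoxybenzyl donor that a trace of acid activates.

Step 16
Reactants: 7 (4S,5R)-5-Ar1-4-hydroxy-4-(hydroxymethyl)oxolan-2-one; 22 DBF-methyl 2,2,2-trichloroacetimidate
Product: 23 (4S,5R)-5-Ar1-4-hydroxy-4-[(DBF-methoxy)methyl]oxolan-2-one
Conditions: camphorsulfonic acid (10 mol%), 4 Å MS, CH2Cl2, 0 °C
Reagents that add atoms: none
Why: Acid-catalysed trichloroacetimidate etherification through the p-alkoxybenzyl cation, which the primary hydroxyl of 7 captures in preference to the hindered tertiary one.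

Step 17
Reactants: 23 (4S,5R)-5-Ar1-4-hydroxy-4-[(DBF-methoxy)methyl]oxolan-2-one
Product: 24 (4S,5R)-5-Ar1-4-[(DBF-methoxy)methyl]-4-(triethylsilyloxy)oxolan-2-one
Conditions: Et3SiOTf, 2,6-lutidine, CH2Cl2, −78 → 0 °C
Reagents that add atoms: triethylsilyl trifluoromethanesulfonate, CC[Si](CC)(CC)OS(=O)(=O)C(F)(F)F
Why: Silyl triflate silylation of the tertiary alcohol; the silyl ether blocks O–H insertion and oxygen-assisted 1,2-shifts at the carbenoid stage.

Step 18
Reactants: 24 (4S,5R)-5-Ar1-4-[(DBF-methoxy)methyl]-4-(triethylsilyloxy)oxolan-2-one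
Product: 27 (4S,5R)-5-Ar1-3-diazo-4-[(DBF-methoxy)methyl]-4-(triethylsilyloxy)oxolan-2-one, via lithium enolate 25 (not isolated), via trifluoroacetyl lactone 26 (not isolated)
Conditions: LiN(SiMe3)2, THF, −78 °C; CF3CO2CH2CF3, −78 °C; 5% aq. HCl wash; then MsN3, Et3N, H2O (1 equiv), MeCN, rt
Reagents that add atoms: methanesulfonyl azide, CS(=O)(=O)N=[N+]=[N-]; lithium bis(trimethylsilyl)amide, [Li]N([Si](C)(C)C)[Si](C)(C)C (its lithium stays in 25 only); 2,2,2-trifluoroethyl trifluoroacetate, O=C(OCC(F)(F)F)C(F)(F)F (its trifluoroacetyl group stays in 26 only)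
Why: Detrifluoroacetylative diazo transfer of the Regitz type: the kinetic lactone enolate is C-acylated at −78 °C before it can expel the β-silyloxy group, and the activated β-dicarbonyl compound then takes up the diazo group with loss of the trifluoroacetyl group.

Step 19
Reactants: 27 (4S,5R)-5-Ar1-3-diazo-4-[(DBF-methoxy)methyl]-4-(triethylsilyloxy)oxolan-2-one
Product: 28 (3R,3aS,6R,6aR)-3-Ar1-6-DBF-3a-(triethylsilyloxy)tetrahydro-1H,3H-furo[3,4-c]furan-1-one (cis-fused; 6-DBF endo on the side of C1; 3-Ar1 exo on the side of the 3a-silyloxy group)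
Conditions: Rh2(OAc)4 (2 mol%), CH2Cl2, 40 °C, slow addition of 27
Reagents that add atoms: none
Why: Rh2(OAc)4 expels N2 from 27, and the electrophilic rhodium carbenoid at the lactone α-carbon inserts into one O–CH2–aryl C–H bond of the ether arm through a concerted, asynchronous three-centre transition state with hydride-transfer character; the closest known reaction type is the dirhodium tetraacetate-catalysed 1,5 C–H insertion of α-diazo-γ-butyrolactones that carry a benzyloxymethyl group on the β-carbon, which gives endo-aryl furofuranones. The oxolane closes as a 1,5-insertion (new bond C6–C6a, five-membered ring through the arm oxygen), and a five-membered ring annulated on the lactone across C3a–C6a can only be cis-fused. C6a is therefore fixed by C3a (set in step 4), with its hydrogen on the face of the 3a-silyloxy group. At C6 the aryl group should be placed on the side of the lactone carbonyl (endo), the kinetic preference of this insertion class that also operates in step 11, and the exo position of the C3 aryl group leaves the concave face free for it. The step needs site selectivity for the arm C–H over other C–H bonds and over 1,2-shifts: the arm CH2 is the only C–H that is five atoms away, α to oxygen and benzylic to an electron-rich ring, C3a carries no hydrogen that could migrate, and slow addition keeps carbene dimerisation down.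

Step 20
Reactants: 28 (3R,3aS,6R,6aR)-3-Ar1-6-DBF-3a-(triethylsilyloxy)tetrahydro-1H,3H-furo[3,4-c]furan-1-one
Product: 29 (2R,3R,4S)-2-DBF-4-[(4-hydroxy-3-methoxyphenyl)methyl]-4-(triethylsilyloxy)oxolane-3-carboxylic acid
Conditions: H2 (1 atm), 10% Pd/C, EtOAc, rt, stopped after uptake of 2 equiv
Reagents that add atoms: none
Why: Catalytic hydrogenolysis: the aryl benzyl ether falls first, and the benzylic lactone C–O bond (a benzylic ester on the ring that now carries a free para-hydroxyl) should be cleaved next, ahead of the benzylic ether bonds of the oxolane and the dihydrobenzofuran, which have poorer leaving groups and, for the latter, an aryl ring shielded by the bulky silyl ether; the lactone benzylic centre becomes CH2 and no other centre is touched.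

Step 21
Reactants: 29 (2R,3R,4S)-2-DBF-4-[(4-hydroxy-3-methoxyphenyl)methyl]-4-(triethylsilyloxy)oxolane-3-carboxylic acid
Product: 30 [(2R,3R,4S)-2-DBF-4-[(4-hydroxy-3-methoxyphenyl)methyl]-4-(triethylsilyloxy)oxolan-3-yl]methanol
Conditions: BH3·THF, THF, 0 °C → rt; MeOH quench
Reagents that add atoms: none
Why: Borane reduction of the carboxylic acid through its acyloxyborane, which leaves silyl ethers, aryl ethers and the phenol (after methanolysis of its borate) unchanged.

Step 22
Reactants: 30 [(2R,3R,4S)-2-DBF-4-[(4-hydroxy-3-methoxyphenyl)methyl]-4-(triethylsilyloxy)oxolan-3-yl]methanol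
Product: 31 (2R,3R,4S)-4-[(4-hydroxy-3-methoxyphenyl)methyl]-2-[(2R,3R)-2-(4-hydroxy-3-methoxyphenyl)-3-(hydroxymethyl)-7-methoxy-2,3-dihydro-1-benzofuran-5-yl]-3-(hydroxymethyl)oxolan-4-ol (CNP0284796.1)
Conditions: Bu4NF, AcOH, THF, rt
Reagents that add atoms: none
Why: Fluoride-induced cleavage of the tertiary triethylsilyl, primary tert-butyldimethylsilyl and aryl triisopropylsilyl ethers, buffered with acetic acid so that the free guaiacol units are not exposed as phenoxides.

**Compound list**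

1 | 4-(benzyloxy)-3-methoxybenzaldehyde | COc1cc(C=O)ccc1OCc1ccccc1 | starting material
2 | dimethyl succinate | COC(=O)CCC(=O)OC | starting material
3 | (3E)-4-Ar1-3-(methoxycarbonyl)but-3-enoic acid | COC(=O)/C(=C/c1ccc(OCc2ccccc2)c(OC)c1)CC(=O)O | intermediate
4 | 4-tert-butyl 1-methyl (2E)-2-(Ar1-methylidene)butanedioate | COC(=O)/C(=C/c1ccc(OCc2ccccc2)c(OC)c1)CC(=O)OC(C)(C)C | intermediate
5 | tert-butyl (3E)-4-Ar1-3-(hydroxymethyl)but-3-enoate | OC/C(=C/c1ccc(OCc2ccccc2)c(OC)c1)CC(=O)OC(C)(C)C | intermediate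
6 | tert-butyl 2-[(2S,3S)-3-Ar1-2-(hydroxymethyl)oxiran-2-yl]acetate | CC(C)(C)OC(=O)C[C@@]1(CO)O[C@H]1c1ccc(OCc2ccccc2)c(OC)c1 | intermediate (not isolated)
7 | (4S,5R)-5-Ar1-4-hydroxy-4-(hydroxymethyl)oxolan-2-one | OC[C@@]1(O)CC(=O)O[C@@H]1c1ccc(OCc2ccccc2)c(OC)c1 | intermediate
8 | vanillin | COc1cc(C=O)ccc1O | starting material
9 | 3-methoxy-4-[tri(propan-2-yl)silyloxy]benzaldehyde | COc1cc(C=O)ccc1O[Si](C(C)C)(C(C)C)C(C)C | intermediate
10 | Ar2-methanol | COc1cc(CO)ccc1O[Si](C(C)C)(C(C)C)C(C)C | intermediate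
11 | 5-bromo-2-hydroxy-3-methoxybenzaldehyde | COc1cc(Br)cc(C=O)c1O | starting material
12 | 5-bromo-3-methoxy-2-(Ar2-methoxy)benzaldehyde | COc1cc(Br)cc(C=O)c1OCc1ccc(O[Si](C(C)C)(C(C)C)C(C)C)c(OC)c1 | intermediate
13 | 5-bromo-1-methoxy-3-(2-methoxyethenyl)-2-(Ar2-methoxy)benzene (E/Z mixture) | COC=Cc1cc(Br)cc(OC)c1OCc1ccc(O[Si](C(C)C)(C(C)C)C(C)C)c(OC)c1 | intermediate
14 | methyl 2-[5-bromo-3-methoxy-2-(Ar2-methoxy)phenyl]acetate | COC(=O)Cc1cc(Br)cc(OC)c1OCc1ccc(O[Si](C(C)C)(C(C)C)C(C)C)c(OC)c1 | intermediate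
15 | methyl 2-[5-bromo-3-methoxy-2-(Ar2-methoxy)phenyl]-2-diazoacetate | COC(=O)C(=[N+]=[N-])c1cc(Br)cc(OC)c1OCc1ccc(O[Si](C(C)C)(C(C)C)C(C)C)c(OC)c1 | intermediate
16 | methyl (2R,3S)-5-bromo-7-methoxy-2-Ar2-2,3-dihydro-1-benzofuran-3-carboxylate (cis) | Brc1cc(OC)c2c(c1)[C@H](C(=O)OC)[C@H](c1ccc(O[Si](C(C)C)(C(C)C)C(C)C)c(OC)c1)O2 | intermediate
17 | [(2R,3R)-5-bromo-7-methoxy-2-Ar2-2,3-dihydro-1-benzofuran-3-yl]methanol (cis) | Brc1cc(OC)c2c(c1)[C@H](CO)[C@H](c1ccc(O[Si](C(C)C)(C(C)C)C(C)C)c(OC)c1)O2 | intermediate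
18 | (2R,3R)-5-bromo-3-{[tert-butyl(dimethyl)silyl]oxymethyl}-7-methoxy-2-Ar2-2,3-dihydro-1-benzofuran | Brc1cc(OC)c2c(c1)[C@H](CO[Si](C)(C)C(C)(C)C)[C@H](c1ccc(O[Si](C(C)C)(C(C)C)C(C)C)c(OC)c1)O2 | intermediate
19 | DBF-lithium (5-lithio compound) | [Li]c1cc(OC)c2c(c1)[C@H](CO[Si](C)(C)C(C)(C)C)[C@H](c1ccc(O[Si](C(C)C)(C(C)C)C(C)C)c(OC)c1)O2 | intermediate (not isolated)
20 | DBF-carbaldehyde | O=Cc1cc(OC)c2c(c1)[C@H](CO[Si](C)(C)C(C)(C)C)[C@H](c1ccc(O[Si](C(C)C)(C(C)C)C(C)C)c(OC)c1)O2 | intermediate (not isolated)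
21 | DBF-methanol | OCc1cc(OC)c2c(c1)[C@H](CO[Si](C)(C)C(C)(C)C)[C@H](c1ccc(O[Si](C(C)C)(C(C)C)C(C)C)c(OC)c1)O2 | intermediate
22 | DBF-methyl 2,2,2-trichloroacetimidate | N=C(OCc1cc(OC)c2c(c1)[C@H](CO[Si](C)(C)C(C)(C)C)[C@H](c1ccc(O[Si](C(C)C)(C(C)C)C(C)C)c(OC)c1)O2)C(Cl)(Cl)Cl | intermediate
23 | (4S,5R)-5-Ar1-4-hydroxy-4-[(DBF-methoxy)methyl]oxolan-2-one | C(OCc1cc(OC)c2c(c1)[C@H](CO[Si](C)(C)C(C)(C)C)[C@H](c1ccc(O[Si](C(C)C)(C(C)C)C(C)C)c(OC)c1)O2)[C@@]1(O)CC(=O)O[C@@H]1c1ccc(OCc2ccccc2)c(OC)c1 | intermediate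
24 | (4S,5R)-5-Ar1-4-[(DBF-methoxy)methyl]-4-(triethylsilyloxy)oxolan-2-one | C(OCc1cc(OC)c2c(c1)[C@H](CO[Si](C)(C)C(C)(C)C)[C@H](c1ccc(O[Si](C(C)C)(C(C)C)C(C)C)c(OC)c1)O2)[C@@]1(O[Si](CC)(CC)CC)CC(=O)O[C@@H]1c1ccc(OCc2ccccc2)c(OC)c1 | intermediate
25 | lithium enolate of 24 | C(OCc1cc(OC)c2c(c1)[C@H](CO[Si](C)(C)C(C)(C)C)[C@H](c1ccc(O[Si](C(C)C)(C(C)C)C(C)C)c(OC)c1)O2)[C@@]1(O[Si](CC)(CC)CC)C=C(O[Li])O[C@@H]1c1ccc(OCc2ccccc2)c(OC)c1 | intermediate (not isolated)
26 | 3-(trifluoroacetyl) derivative of 24 (C3 epimers or enol) | C(OCc1cc(OC)c2c(c1)[C@H](CO[Si](C)(C)C(C)(C)C)[C@H](c1ccc(O[Si](C(C)C)(C(C)C)C(C)C)c(OC)c1)O2)[C@@]1(O[Si](CC)(CC)CC)C(C(=O)C(F)(F)F)C(=O)O[C@@H]1c1ccc(OCc2ccccc2)c(OC)c1 | intermediate (not isolated)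
27 | (4S,5R)-5-Ar1-3-diazo-4-[(DBF-methoxy)methyl]-4-(triethylsilyloxy)oxolan-2-one | C(OCc1cc(OC)c2c(c1)[C@H](CO[Si](C)(C)C(C)(C)C)[C@H](c1ccc(O[Si](C(C)C)(C(C)C)C(C)C)c(OC)c1)O2)[C@@]1(O[Si](CC)(CC)CC)C(=[N+]=[N-])C(=O)O[C@@H]1c1ccc(OCc2ccccc2)c(OC)c1 | intermediate (key-step precursor)
28 | (3R,3aS,6R,6aR)-3-Ar1-6-DBF-3a-(triethylsilyloxy)tetrahydro-1H,3H-furo[3,4-c]furan-1-one | COc1cc([C@H]2OC(=O)[C@@H]3[C@H](c4cc(OC)c5c(c4)[C@H](CO[Si](C)(C)C(C)(C)C)[C@H](c4ccc(O[Si](C(C)C)(C(C)C)C(C)C)c(OC)c4)O5)OC[C@]23O[Si](CC)(CC)CC)ccc1OCc1ccccc1 | intermediate (key-step product)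
29 | (2R,3R,4S)-2-DBF-4-[(4-hydroxy-3-methoxyphenyl)methyl]-4-(triethylsilyloxy)oxolane-3-carboxylic acid | COc1cc(C[C@@]2(O[Si](CC)(CC)CC)CO[C@@H](c3cc(OC)c4c(c3)[C@H](CO[Si](C)(C)C(C)(C)C)[C@H](c3ccc(O[Si](C(C)C)(C(C)C)C(C)C)c(OC)c3)O4)[C@H]2C(=O)O)ccc1O | intermediate
30 | [(2R,3R,4S)-2-DBF-4-[(4-hydroxy-3-methoxyphenyl)methyl]-4-(triethylsilyloxy)oxolan-3-yl]methanol | COc1cc(C[C@@]2(O[Si](CC)(CC)CC)CO[C@@H](c3cc(OC)c4c(c3)[C@H](CO[Si](C)(C)C(C)(C)C)[C@H](c3ccc(O[Si](C(C)C)(C(C)C)C(C)C)c(OC)c3)O4)[C@H]2CO)ccc1O | intermediate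
31 | CNP0284796.1, (2R,3R,4S)-4-[(4-hydroxy-3-methoxyphenyl)methyl]-2-[(2R,3R)-2-(4-hydroxy-3-methoxyphenyl)-3-(hydroxymethyl)-7-methoxy-2,3-dihydro-1-benzofuran-5-yl]-3-(hydroxymethyl)oxolan-4-ol | COc1cc(C[C@@]2(O)CO[C@@H](c3cc(OC)c4c(c3)[C@H](CO)[C@H](c3ccc(O)c(OC)c3)O4)[C@H]2CO)ccc1O | target

**Step count**

Total: 22 steps. Longest linear sequence: 18 steps (vanillin 8 → 31, steps 5–22). The lactone branch (steps 1–4) joins at step 16.

**Steps most likely to fail**

Step 18. The lithium enolate 25 may expel triethylsilanolate (E1cB) to a butenolide before it is C-acylated, or the acylation may stall on the hindered α-carbon. The fallback sets out from 23 and comes back at 27, and keeps the tertiary hydroxyl free during enolate chemistry. Two equivalents of LiN(SiMe3)2 at −78 °C would give the alkoxide–enolate dianion of 23, whose β-oxide cannot leave. Claisen formylation with ethyl formate would give the formyl lactone F1. Regitz deformylative diazo transfer (4-acetamidobenzenesulfonyl azide, Et3N, MeCN) would give the hydroxy diazo lactone F2. Silylation of F2 with Et3SiOTf and 2,6-lutidine at −78 °C would then give 27.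

Step 20. Hydrogenolysis may run on into the benzylic C–O bonds of the oxolane or the dihydrobenzofuran, or may stall at the hindered lactone carbon once the benzyl ether is gone. The fallback sets out from 28 and comes back at 29, and replaces the catalytic cleavage of the lactone bond by an ionic one. Transfer hydrogenolysis (10% Pd/C, cyclohexa-1,4-diene, EtOAc) would remove only the aryl benzyl ether and give the phenol lactone F3. Treatment of F3 with NaBH4 and aq. NaOH in THF–EtOH would let the para-phenoxide expel the lactone carboxylate as a p-quinone methide, which borohydride reduces by 1,6-addition to give 29 after acidification. Only ring A carries a free phenol, so only its benzylic C–O bond can ionise; the quinone methide has no hydrogen on the neighbouring quaternary carbon and cannot tautomerise.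

Step 19. The carbenoid may be diverted into a 1,2-shift of a substituent of the silyloxy-bearing carbon, into a C–H bond of the silyl ethyl groups or into dimer, or a stepwise hydride transfer may erode the endo preference. The fallback sets out from 7 and aldehyde 20 (isolated by stopping step 14 before the borohydride stage) and comes back at 28, and forms the C6–C6a bond by an aldol addition and the oxolane by O-alkylation.
- Silylation of both hydroxyls of 7 (Et3SiOTf, 2,6-lutidine) would give the bis(triethylsilyl) ether F4.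
- Its lithium enolate (LiN(SiMe3)2, THF, −78 °C) should add to 20 anti to the silyloxy and aryl groups and, as an E-enolate in a Zimmerman–Traxler transition state, give the anti aldol adduct F5.
- Pyridinium p-toluenesulfonate in MeOH at 0 °C would free only the primary hydroxyl to give the diol F6.
- TsCl in pyridine would sulfonylate the primary hydroxyl to give the tosylate F7.
- NaH in THF would close the oxolane by intramolecular Williamson etherification (5-exo-tet) with retention at the benzylic carbon, which gives 28.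

Further compounds
F1 | step 18 | (4S,5R)-5-Ar1-3-formyl-4-hydroxy-4-[(DBF-methoxy)methyl]oxolan-2-one (C3 epimers or hydroxymethylene form) | C(OCc1cc(OC)c2c(c1)[C@H](CO[Si](C)(C)C(C)(C)C)[C@H](c1ccc(O[Si](C(C)C)(C(C)C)C(C)C)c(OC)c1)O2)[C@@]1(O)C(C=O)C(=O)O[C@@H]1c1ccc(OCc2ccccc2)c(OC)c1
F2 | step 18 | (4S,5R)-5-Ar1-3-diazo-4-hydroxy-4-[(DBF-methoxy)methyl]oxolan-2-one | C(OCc1cc(OC)c2c(c1)[C@H](CO[Si](C)(C)C(C)(C)C)[C@H](c1ccc(O[Si](C(C)C)(C(C)C)C(C)C)c(OC)c1)O2)[C@@]1(O)C(=[N+]=[N-])C(=O)O[C@@H]1c1ccc(OCc2ccccc2)c(OC)c1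
F3 | step 20 | (3R,3aS,6R,6aR)-6-DBF-3-(4-hydroxy-3-methoxyphenyl)-3a-(triethylsilyloxy)tetrahydro-1H,3H-furo[3,4-c]furan-1-one | COc1cc([C@H]2OC(=O)[C@@H]3[C@H](c4cc(OC)c5c(c4)[C@H](CO[Si](C)(C)C(C)(C)C)[C@H](c4ccc(O[Si](C(C)C)(C(C)C)C(C)C)c(OC)c4)O5)OC[C@]23O[Si](CC)(CC)CC)ccc1O
F4 | step 19 | (4S,5R)-5-Ar1-4-(triethylsilyloxy)-4-[(triethylsilyloxy)methyl]oxolan-2-one | CC[Si](CC)(CC)OC[C@@]1(O[Si](CC)(CC)CC)CC(=O)O[C@@H]1c1ccc(OCc2ccccc2)c(OC)c1
F5 | step 19 | anti aldol adduct of F4 and 20: 5-Ar1-3-[DBF(hydroxy)methyl]-4-(triethylsilyloxy)-4-[(triethylsilyloxy)methyl]oxolan-2-one (C3 substituent cis to the CH2OSiEt3 group; carbinol carbon as C6 of 28) | O=C1O[C@H](c2ccc(OCc3ccccc3)c(OC)c2)[C@](CO[Si](CC)(CC)CC)(O[Si](CC)(CC)CC)[C@H]1[C@@H](O)c1cc(OC)c2c(c1)[C@H](CO[Si](C)(C)C(C)(C)C)[C@H](c1ccc(O[Si](C(C)C)(C(C)C)C(C)C)c(OC)c1)O2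
F6 | step 19 | primary alcohol from F5: 5-Ar1-3-[DBF(hydroxy)methyl]-4-(hydroxymethyl)-4-(triethylsilyloxy)oxolan-2-one | O=C1O[C@H](c2ccc(OCc3ccccc3)c(OC)c2)[C@](CO)(O[Si](CC)(CC)CC)[C@H]1[C@@H](O)c1cc(OC)c2c(c1)[C@H](CO[Si](C)(C)C(C)(C)C)[C@H](c1ccc(O[Si](C(C)C)(C(C)C)C(C)C)c(OC)c1)O2
F7 | step 19 | primary 4-methylbenzenesulfonate of F6 | O=C1O[C@H](c2ccc(OCc3ccccc3)c(OC)c2)[C@](COS(=O)(=O)c2ccc(C)cc2)(O[Si](CC)(CC)CC)[C@H]1[C@@H](O)c1cc(OC)c2c(c1)[C@H](CO[Si](C)(C)C(C)(C)C)[C@H](c1ccc(O[Si](C(C)C)(C(C)C)C(C)C)c(OC)c1)O2
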